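## Analysis of the target

The target 30 is a (3R)-isoflavan: ring C is the dihydropyran O1–C2–C3–C4, ring A (C4a to C8a) carries a methoxy group on C5, a 3-methylbut-2-enyl (prenyl) group on C6 and a free hydroxyl on C7, and ring B (C1' to C6'), bound to C3, is the benzo ring of a 2,2-dimethyl-2H-chromene with the pyran oxygen on C2', the vinyl carbon on C3' and a free hydroxyl on C4'. C3 is the only stereocenter; it is benzylic to ring B, so it is stable while C2 is a methylene group but is easily epimerized in any intermediate in which C2 is a carbonyl carbon. The prenyl and chromene double bonds are electron-rich, which excludes hydrogenation, electrophilic halogen sources and strong acid, and a prenyl group next to a free phenol cyclizes to a chroman under strong acid. The real difficulty is ring A, a phloroglucinol whose three oxygens are all different (methyl ether, free phenol, ring ether) and whose prenyl group must sit at C6 and not at C8. On a 1,3,5-trioxygenated benzene neither electrophilic substitution nor metalation tells these positions apart reliably. The plan rests on the fact that O1 on C8a is meta to the oxygens on C5 and C7, so that C8a becomes the β-carbon of a cyclohexadienone once the 7-phenol is oxidized at its para carbon C4a. C4a already holds the chain C4–C3–C2, whose terminal oxygen reaches C8a through a six-membered transition state. Ring A can therefore enter as a resorcinol derivative with only two oxygens and the prenyl position between them, and the third oxygen is attached last, from inside the molecule.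

## Retrosynthetic reasoning

**30 from 29.** The last bond cut is the O–Si bond at the 4'-oxygen. A silyl ether is chosen there because ring A needs an acetal for its lithiation, and two acetals could not be told apart later. Desilylation by a fluoride source also spares the ortho-prenylphenol and the chromene from a final acid treatment.

**29 from 26 (key disconnection).** The O1–C8a bond is cut. It is the one ring-A bond that no aromatic substitution can make, being meta to both donors. In the dearomatized form 26 the polarity is reversed: C8a is the unsubstituted β-carbon of a dienone and the C2 oxygen is a tethered nucleophile. The forward reaction must free the C2 alkoxide (27), add it to C8a and not to C5 (28), and then expel the C4a methoxy group with the C8a hydrogen to restore the arene. The configuration at C4a is lost on aromatization, so 26 may be a mixture of epimers.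

**26 from 25.** The C4a–OMe bond is cut, which corresponds to oxidative dearomatization of the 7-phenol in an alcohol solvent. The C2 hydroxyl must be masked as its acetate, because a free hydroxyl would capture the ipso carbon C4a and give a five-membered spiro ether. Ring B must be a non-phenolic ether so that only ring A is oxidized.

**25 from 21 by way of 23 and 22.** These are functional-group changes only: selective cleavage of the ring-A acetal without protic acid (through 24), acetylation, and reductive removal of the auxiliary. After the reduction C3 is no longer next to a carbonyl group and is configurationally secure.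

**21 from 19 and 7.** The C3–C4 bond is cut. This splits the molecule into halves of similar size and places the stereocenter α to an imide, where the chiral auxiliary controls it. The (4R)-benzyl auxiliary 17 leads to (R) at C3, because the ring-B aryl group outranks the new benzylic methylene. The enolate of 19 (20) must be alkylated cold by the reactive benzylic bromide 7.

**7 from 1 by way of 6, 3 and 2.** The C6–prenyl bond is cut. With the benzylic carbon already present as an alkoxide (5), one lithiation between the methoxy and acetal oxygens suffices, and prenyl bromide 4 is introduced through an arylcopper species. No second metalation has to be done next to the benzylic and allylic methylene of a prenyl arene. Aldehyde 1 already holds the methoxy group ortho and the hydroxyl para to the future C4.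

**19 from 16 and 17, and 16 from 13 by way of 15 and 14.** The imide N–C bond is cut (through 18), then one carbon is removed from the arylacetic acid. The aldehyde 13 is the natural product of the chromene synthesis, and Wittig homologation, hydrolysis and oxidation turn it into 16 without strong alkoxide base, which the silyl ether would not survive.

**13 from 8 by way of 11 and 9, with 10.** The pyran O–C bond and the C3'–vinyl bond are cut. In 8 the hydroxyl next to the formyl group is hydrogen-bonded, so the other one is silylated selectively (9). Etherification of the remaining hydroxyl with 10 and an aromatic propargyl Claisen cascade (through 12) can then use only the carbon between the two oxygens. This places the pyran oxygen next to the future C1'.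

## Alternatives that were turned down

Alternative 1: ring C as a lactone from an ortho-quinone methide and a catalytically generated ammonium enolate.
- Disconnection: C3–C4 and O1–C2 are cut together.
- Forward key step: base releases an ortho-quinone methide of ring A from the sulfone A1. A chiral isothiourea catalyst with Cs2CO3 turns an activated derivative of the ring-B arylacetic acid A2 into an ammonium enolate. Their formal [4+2] union gives the lactone A3.
- For it: it is more convergent than the chosen route, closes ring C and sets C3 in one catalytic operation, and needs no stoichiometric auxiliary. On these points it is stronger.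
- Against it:
  - A1 must already contain ring A with three different oxygens, a free phenol at C8a and the prenyl group at C6. Placing the prenyl group at C6 and not at C8 on a phloroglucinol is the unsolved regiochemical problem.
  - The methide is unsubstituted at its methylene carbon and very electron-rich, so oligomerization competes.
  - In A3 the C3 hydrogen is benzylic and α to an aryl ester, so the carbonate base can erode the configuration.
  - C2 arrives as a carbonyl carbon. It must be reduced and ring C closed a second time or deoxygenated, and two acetals must then be removed with acid from an ortho-prenylphenol.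
- Comparison: the chosen route pays with an auxiliary and a longer linear sequence. In return it needs only a two-oxygen ring A, whose substitution is unambiguous, and keeps C3 away from a carbonyl group from step 13 onwards.

Alternative 2: building ring A from acyclic partners by thermal benzannulation of a cyclobutenone with an ynol ether.
- Disconnection: C4a–C8a, C5–C6 and C8–C8a are cut, so ring A does not come from an arene.
- Forward key step: the cyclobutenone A4 opens on heating to a vinylketene, which combines with the chiral ynol ether A5 by [2+2] cycloaddition, ring opening and 6π closure (Danheiser benzannulation) to the fully substituted phenol A6. Ring C is then closed by a Mitsunobu reaction at the C8a hydroxyl.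
- For it: every substituent of ring A is fixed by the connectivity of the partners, so there is no regiochemical question, and the conditions are neutral. On certainty of the ring-A pattern it is stronger than the chosen route, whose key step is untested.
- Against it:
  - A4 is not a stock compound, and 3-siloxycyclobutenones are hydrolytically labile.
  - A5 requires a methyl ynol ether on a chain that already carries the stereocenter. Alkylating a metalated alkoxyacetylene with a β-branched primary electrophile is slow, and the product is acid-sensitive.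
  - The ketene intermediates are formed at elevated temperature beside two nucleophilic alkenes.
  - After the key step a selective desilylation, the ring closure and a double desilylation remain.
- Comparison: both fragments need more steps than 7 and 19, and the stereocenter must still be made separately. The chosen route is shorter and uses stable intermediates, at the price of one unprecedented step.

Alternative 3: assembling ring B as a cyclohexane-1,3-dione and aromatizing it afterwards.
- Disconnection: C1'–C6' and C3'–C4' of ring B are cut.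
- Forward key step: under KOtBu the methylene carbon of the ketone A7 that lies between C3 and the carbonyl group adds to methyl acrylate A8, and the keto ester so formed closes by Claisen condensation of the methyl carbon onto the ester to the dione A9. Ring B is then aromatized and the pyran is annulated.
- For it: no arylacetic acid homologation is needed, pyran annulation onto a 1,3-dione is a dependable condensation, and C3 is β to the carbonyl groups and safe.
- Against it:
  - A7 already contains ring A and ring C with the C3 stereocenter, so the hard part of the molecule is only moved into the synthesis of A7.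
  - On the 4-substituted dione A9 the pyran can form on either carbonyl oxygen, and the hindered one next to C1' is the one required.
  - Aromatization needs a dehydrogenating oxidant in the presence of the prenyl group.
  - At least four steps follow the key step, the last an acidic acetal removal.
- Comparison: this plan spends its strategic step on the easier ring. The chosen route spends it on the bond that is hardest to make, O1–C8a.

Key step: step 17

Remark on the chemistry: the 4'-oxygen is carried as its triisopropylsilyl ether through the key step, and compounds 1, 4, 8, 10 and 17 are taken to be purchasable.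

## Route

Step 1
Reactants: 1 4-hydroxy-2-methoxybenzaldehyde
Product: 2 2-methoxy-4-(methoxymethoxy)benzaldehyde
Conditions: MeOCH2Cl, i-Pr2NEt, CH2Cl2, 0 °C → rt
Reagents that add atoms: chloromethyl methyl ether, COCCl
Why: O-alkylation of the acidic para-formyl phenol gives the acetal, which later directs the lithiation and protects O7 up to step 15.

Step 2
Reactants: 2 2-methoxy-4-(methoxymethoxy)benzaldehyde
Product: 3 [2-methoxy-4-(methoxymethoxy)phenyl]methanol
Conditions: NaBH4, MeOH, 0 °C
Reagents that add atoms: none
Why: Hydride reduction removes the electrophilic formyl group before the organolithium step and provides the future C4 as a benzylic alcohol.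

Step 3
Reactants: 3 [2-methoxy-4-(methoxymethoxy)phenyl]methanol; 4 prenyl bromide (1-bromo-3-methylbut-2-ene)
Product: 6 [2-methoxy-4-(methoxymethoxy)-3-(3-methylbut-2-enyl)phenyl]methanol, via C3,O-dilithio species 5 (not isolated)
Conditions: n-BuLi (2.2 equiv), THF, 0 °C; CuBr·SMe2, −78 °C; then 4, −78 → 0 °C; aq NH4Cl
Reagents that add atoms: none
Why: Directed ortho-metalation: after alkoxide formation the second equivalent of base removes the ring hydrogen flanked by the methoxy and acetal oxygens, the site both can coordinate; transmetalation to the arylcopper lowers the basicity and directs the allylic substitution of 4 to its primary carbon.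

Step 4
Reactants: 6 [2-methoxy-4-(methoxymethoxy)-3-(3-methylbut-2-enyl)phenyl]methanol
Product: 7 1-(bromomethyl)-2-methoxy-4-(methoxymethoxy)-3-(3-methylbut-2-enyl)benzene
Conditions: CBr4, PPh3, CH2Cl2, 0 °C; used crude at once
Reagents that add atoms: tetrabromomethane, BrC(Br)(Br)Br
Why: Appel bromination under neutral conditions spares the acetal and the prenyl alkene; the bromide ionizes easily because of its ortho and para oxygen donors and is therefore not stored.

Step 5
Reactants: 8 2,4-dihydroxybenzaldehyde
Product: 9 2-hydroxy-4-(triisopropylsilyloxy)benzaldehyde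
Conditions: i-Pr3SiCl, imidazole, CH2Cl2, 0 °C → rt
Reagents that add atoms: chlorotriisopropylsilane, CC(C)[Si](Cl)(C(C)C)C(C)C
Why: Selective silylation of the 4-hydroxyl, since the 2-hydroxyl is tied up in a hydrogen bond to the formyl oxygen and is much less nucleophilic.

Step 6
Reactants: 9 2-hydroxy-4-(triisopropylsilyloxy)benzaldehyde; 10 3-chloro-3-methylbut-1-yne
Product: 11 2-(2-methylbut-3-yn-2-yloxy)-4-(triisopropylsilyloxy)benzaldehyde
Conditions: DBU, CuCl2 (cat.), MeCN, 0 °C → rt
Reagents that add atoms: none
Why: Copper-catalysed propargylic etherification, in which a copper acetylide of 10 ionizes and the phenoxide attacks the tertiary carbon, gives the aryl 1,1-dimethylpropargyl ether that direct displacement cannot give.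

Step 7
Reactants: 11 2-(2-methylbut-3-yn-2-yloxy)-4-(triisopropylsilyloxy)benzaldehyde
Product: 13 2,2-dimethyl-5-(triisopropylsilyloxy)-2H-chromene-8-carbaldehyde, via allenyl phenol 12 (not isolated)
Conditions: xylenes, 140 °C
Reagents that add atoms: none
Why: Aromatic propargyl Claisen rearrangement to the only free ortho carbon gives 12 after tautomerization, and a 1,5-hydrogen shift followed by oxa-6π electrocyclization closes the chromene; because the ether oxygen is the one next to the formyl carbon, the pyran oxygen ends on the future C2'.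

Step 8
Reactants: 13 2,2-dimethyl-5-(triisopropylsilyloxy)-2H-chromene-8-carbaldehyde
Product: 14 8-(2-methoxyethenyl)-2,2-dimethyl-5-(triisopropylsilyloxy)-2H-chromene (E/Z mixture)
Conditions: Ph3P(CH2OMe)Cl, NaN(SiMe3)2, THF, 0 °C; then 13, 0 °C → rt
Reagents that add atoms: (methoxymethyl)triphenylphosphonium chloride, COC[P+](c1ccccc1)(c1ccccc1)c1ccccc1.[Cl-]
Why: Wittig methoxymethylenation adds the one carbon needed; the amide base leaves no alkoxide that could attack the aryl silyl ether, and the alkene geometry is irrelevant.

Step 9
Reactants: 14 8-(2-methoxyethenyl)-2,2-dimethyl-5-(triisopropylsilyloxy)-2H-chromene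
Product: 15 2-[2,2-dimethyl-5-(triisopropylsilyloxy)-2H-chromen-8-yl]acetaldehyde
Conditions: 2 M aq HCl, THF, rt
Reagents that add atoms: water, O
Why: Acid hydrolysis of the enol ether by protonation at the benzylic carbon and collapse of the hemiacetal; dilute acid at room temperature leaves the aryl silyl ether and the chromene intact.

Step 10
Reactants: 15 2-[2,2-dimethyl-5-(triisopropylsilyloxy)-2H-chromen-8-yl]acetaldehyde
Product: 16 2-[2,2-dimethyl-5-(triisopropylsilyloxy)-2H-chromen-8-yl]acetic acid
Conditions: NaClO2, NaH2PO4, 2-methyl-2-butene, t-BuOH/H2O, 0 °C → rt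
Reagents that add atoms: sodium chlorite, [Na+].[O-]Cl=O
Why: Pinnick oxidation; the alkene scavenger removes hypochlorous acid before it can attack the chromene double bond.

Step 11
Reactants: 16 2-[2,2-dimethyl-5-(triisopropylsilyloxy)-2H-chromen-8-yl]acetic acid; 17 (R)-4-benzyl-2-oxazolidinone
Product: 19 (4R)-4-benzyl-3-{2-[2,2-dimethyl-5-(triisopropylsilyloxy)-2H-chromen-8-yl]acetyl}oxazolidin-2-one, via mixed pivalic anhydride 18 (not isolated)
Conditions: t-BuCOCl, Et3N, THF, −20 °C; then 17, LiCl, −20 °C → rt
Reagents that add atoms: none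
Why: N-Acylation of the oxazolidinone through the mixed anhydride, whose hindered pivaloyl carbonyl directs attack to the arylacetyl carbonyl; LiCl activates the oxazolidinone as its lithium chelate.

Step 12
Reactants: 19 (4R)-4-benzyl-3-{2-[2,2-dimethyl-5-(triisopropylsilyloxy)-2H-chromen-8-yl]acetyl}oxazolidin-2-one; 7 1-(bromomethyl)-2-methoxy-4-(methoxymethoxy)-3-(3-methylbut-2-enyl)benzene
Product: 21 (4R)-4-benzyl-3-{(2R)-2-[2,2-dimethyl-5-(triisopropylsilyloxy)-2H-chromen-8-yl]-3-[2-methoxy-4-(methoxymethoxy)-3-(3-methylbut-2-enyl)phenyl]propanoyl}oxazolidin-2-one, via sodium (Z)-enolate 20 (not isolated)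
Conditions: NaN(SiMe3)2, THF, −78 °C; then 7, −78 → −40 °C; aq NH4Cl at −78 °C
Reagents that add atoms: none
Why: Evans alkylation: the chelated (Z)-enolate 20 is attacked by the benzylic bromide on the face opposite to the benzyl group of the (4R)-auxiliary, which sets C3 as (R) because the ring-B aryl group outranks the new methylene; low temperature and a cold quench guard the acidic α-aryl hydrogen of 21.

Step 13
Reactants: 21 (4R)-4-benzyl-3-{(2R)-2-[2,2-dimethyl-5-(triisopropylsilyloxy)-2H-chromen-8-yl]-3-[2-methoxy-4-(methoxymethoxy)-3-(3-methylbut-2-enyl)phenyl]propanoyl}oxazolidin-2-one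
Product: 22 (2R)-2-[2,2-dimethyl-5-(triisopropylsilyloxy)-2H-chromen-8-yl]-3-[2-methoxy-4-(methoxymethoxy)-3-(3-methylbut-2-enyl)phenyl]propan-1-ol
Conditions: LiBH4, MeOH (1 equiv), Et2O, 0 °C
Reagents that add atoms: none
Why: Reductive cleavage of the imide carbonyl releases the auxiliary and gives the primary alcohol without enolization, so C3 keeps its configuration and is from here on not adjacent to a carbonyl group.

Step 14
Reactants: 22 (2R)-2-[2,2-dimethyl-5-(triisopropylsilyloxy)-2H-chromen-8-yl]-3-[2-methoxy-4-(methoxymethoxy)-3-(3-methylbut-2-enyl)phenyl]propan-1-ol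
Product: 23 (2R)-2-[2,2-dimethyl-5-(triisopropylsilyloxy)-2H-chromen-8-yl]-3-[2-methoxy-4-(methoxymethoxy)-3-(3-methylbut-2-enyl)phenyl]propyl acetate
Conditions: Ac2O, pyridine, DMAP (cat.), CH2Cl2, 0 °C → rt
Reagents that add atoms: acetic anhydride, CC(=O)OC(C)=O
Why: Acylation masks the C2 hydroxyl so that it cannot capture the ipso carbon during dearomatization; the acetate is also the latent trigger of the key step.

Step 15
Reactants: 23 (2R)-2-[2,2-dimethyl-5-(triisopropylsilyloxy)-2H-chromen-8-yl]-3-[2-methoxy-4-(methoxymethoxy)-3-(3-methylbut-2-enyl)phenyl]propyl acetate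
Product: 25 (2R)-2-[2,2-dimethyl-5-(triisopropylsilyloxy)-2H-chromen-8-yl]-3-[4-hydroxy-2-methoxy-3-(3-methylbut-2-enyl)phenyl]propyl acetate, via aryl trimethylsilyl ether 24 (not isolated)
Conditions: Me3SiOTf, 2,2'-bipyridyl, MeCN, 0 °C → rt; then H2O
Reagents that add atoms: none
Why: Silyl triflate activation of the aromatic methoxymethyl ether in the presence of bipyridyl transfers the methoxymethyl group to nitrogen and leaves 24, which water hydrolyses; no protic acid is present, so the acetate, the hindered silyl ether, the prenyl group and the chromene are untouched.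

Step 16
Reactants: 25 (2R)-2-[2,2-dimethyl-5-(triisopropylsilyloxy)-2H-chromen-8-yl]-3-[4-hydroxy-2-methoxy-3-(3-methylbut-2-enyl)phenyl]propyl acetate
Product: 26 (2R)-3-[1,2-dimethoxy-3-(3-methylbut-2-enyl)-4-oxocyclohexa-2,5-dien-1-yl]-2-[2,2-dimethyl-5-(triisopropylsilyloxy)-2H-chromen-8-yl]propyl acetate (both epimers at C4a)
Conditions: PhI(OAc)2, MeOH, 0 °C
Reagents that add atoms: methanol, CO
Why: Oxidative dearomatization of a para-alkylphenol by a trivalent iodine reagent: ligand exchange at the phenol oxygen makes the ring electrophilic and the solvent adds at the para carbon C4a; only ring A has a free phenol, and the acetate prevents spiro ether formation.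

Step 17
Reactants: 26 (2R)-3-[1,2-dimethoxy-3-(3-methylbut-2-enyl)-4-oxocyclohexa-2,5-dien-1-yl]-2-[2,2-dimethyl-5-(triisopropylsilyloxy)-2H-chromen-8-yl]propyl acetate
Product: 29 (3R)-3-[2,2-dimethyl-5-(triisopropylsilyloxy)-2H-chromen-8-yl]-5-methoxy-6-(3-methylbut-2-enyl)chroman-7-ol, via deacetylated dienone 27 (not isolated), via bicyclic oxa-Michael adduct 28 (not isolated)
Conditions: K2CO3 (cat.), MeOH, 0 °C → rt; then solvent change, camphorsulfonic acid (cat.), CH2Cl2, rt → 40 °C
Reagents that add atoms: none
Why: Proposed new method: catalytic methoxide takes the acetyl group off 26 and the primary alkoxide of 27 adds to C8a, the hydrogen-bearing β-carbon of the dienone, which forms the O1–C8a bond and closes ring C in the 6-exo-trig mode to give 28; the closest known reaction types are the intramolecular oxa-Michael addition of tethered alcohols to 4,4-disubstituted cyclohexadienones and the conjugate addition to quinol ethers or quinone monoketals that ends in loss of the 4-substituent and rearomatization, and their combination in one tethered substrate is not documented. After the solvent change, camphorsulfonic acid enolizes the C7 ketone towards C8 and ionizes the tertiary allylic methoxy group on C4a; the resulting cation is the arenium ion of 29 protonated at C8a, and loss of that proton restores ring A with O1 meta to both other oxygens. No stereocenter is created that persists: C4a and C8a become sp2 carbons, so both epimers of 26 converge and the ring fusion of 28 is immaterial, while C3 is not acidic and stays (R). The selectivity required is between the two dienone β-carbons, and the substrate secures it because C5 is a fully substituted, donor-bearing vinylogous ester carbon next to the quaternary centre, whereas C8a carries only hydrogen. Any exchange at C5 is reversible in methanol, while the adduct at C8a is removed irreversibly by aromatization. The oxygens on C5 and C7 sit at nodal positions of the cation and do not assist the ionization, so gentle warming may be needed; the acid is kept weak and catalytic so that the prenyl group does not add to the new 7-hydroxyl.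

Step 18
Reactants: 29 (3R)-3-[2,2-dimethyl-5-(triisopropylsilyloxy)-2H-chromen-8-yl]-5-methoxy-6-(3-methylbut-2-enyl)chroman-7-ol
Product: 30 (3R)-3-(5-hydroxy-2,2-dimethyl-2H-chromen-8-yl)-5-methoxy-6-(3-methylbut-2-enyl)chroman-7-ol
Conditions: Bu4NF, THF, 0 °C; aq NH4Cl
Reagents that add atoms: none
Why: Fluoride cleaves the aryl silyl ether; no acid touches the ortho-prenylphenol or the chromene, and C3 is unaffected.

## Compound list

1 | 4-hydroxy-2-methoxybenzaldehyde | COc1cc(O)ccc1C=O | starting material
2 | 2-methoxy-4-(methoxymethoxy)benzaldehyde | COCOc1ccc(C=O)c(OC)c1 | intermediate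
3 | [2-methoxy-4-(methoxymethoxy)phenyl]methanol | COCOc1ccc(CO)c(OC)c1 | intermediate
4 | prenyl bromide (1-bromo-3-methylbut-2-ene) | CC(C)=CCBr | starting material
5 | C3,O-dilithio species of 3 (lithium alkoxide, aryllithium between the two oxygens) | COCOc1ccc(CO[Li])c(OC)c1[Li] | intermediate
6 | [2-methoxy-4-(methoxymethoxy)-3-(3-methylbut-2-enyl)phenyl]methanol | COCOc1ccc(CO)c(OC)c1CC=C(C)C | intermediate
7 | 1-(bromomethyl)-2-methoxy-4-(methoxymethoxy)-3-(3-methylbut-2-enyl)benzene | COCOc1ccc(CBr)c(OC)c1CC=C(C)C | intermediate
8 | 2,4-dihydroxybenzaldehyde | O=Cc1ccc(O)cc1O | starting material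
9 | 2-hydroxy-4-(triisopropylsilyloxy)benzaldehyde | O=Cc1ccc(O[Si](C(C)C)(C(C)C)C(C)C)cc1O | intermediate
10 | 3-chloro-3-methylbut-1-yne | C#CC(C)(C)Cl | starting material
11 | 2-(2-methylbut-3-yn-2-yloxy)-4-(triisopropylsilyloxy)benzaldehyde | O=Cc1ccc(O[Si](C(C)C)(C(C)C)C(C)C)cc1OC(C)(C)C#C | intermediate
12 | 2-hydroxy-3-(3-methylbuta-1,2-dienyl)-4-(triisopropylsilyloxy)benzaldehyde (allenyl phenol) | O=Cc1ccc(O[Si](C(C)C)(C(C)C)C(C)C)c(C=C=C(C)C)c1O | intermediate
13 | 2,2-dimethyl-5-(triisopropylsilyloxy)-2H-chromene-8-carbaldehyde | O=Cc1ccc(O[Si](C(C)C)(C(C)C)C(C)C)c2c1OC(C)(C)C=C2 | intermediate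
14 | 8-(2-methoxyethenyl)-2,2-dimethyl-5-(triisopropylsilyloxy)-2H-chromene (E/Z mixture) | COC=Cc1ccc(O[Si](C(C)C)(C(C)C)C(C)C)c2c1OC(C)(C)C=C2 | intermediate
15 | 2-[2,2-dimethyl-5-(triisopropylsilyloxy)-2H-chromen-8-yl]acetaldehyde | O=CCc1ccc(O[Si](C(C)C)(C(C)C)C(C)C)c2c1OC(C)(C)C=C2 | intermediate
16 | 2-[2,2-dimethyl-5-(triisopropylsilyloxy)-2H-chromen-8-yl]acetic acid | OC(=O)Cc1ccc(O[Si](C(C)C)(C(C)C)C(C)C)c2c1OC(C)(C)C=C2 | intermediate
17 | (R)-4-benzyl-2-oxazolidinone | O=C1N[C@H](Cc2ccccc2)CO1 | starting material
18 | mixed anhydride of 16 with pivalic acid | CC(C)(C)C(=O)OC(=O)Cc1ccc(O[Si](C(C)C)(C(C)C)C(C)C)c2c1OC(C)(C)C=C2 | intermediate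
19 | (4R)-4-benzyl-3-{2-[2,2-dimethyl-5-(triisopropylsilyloxy)-2H-chromen-8-yl]acetyl}oxazolidin-2-one | O=C(Cc1ccc(O[Si](C(C)C)(C(C)C)C(C)C)c2c1OC(C)(C)C=C2)N1[C@H](Cc2ccccc2)COC1=O | intermediate
20 | sodium (Z)-enolate of 19 | [Na]O/C(=C\c1ccc(O[Si](C(C)C)(C(C)C)C(C)C)c2c1OC(C)(C)C=C2)N1[C@H](Cc2ccccc2)COC1=O | intermediate
21 | (4R)-4-benzyl-3-{(2R)-2-[2,2-dimethyl-5-(triisopropylsilyloxy)-2H-chromen-8-yl]-3-[2-methoxy-4-(methoxymethoxy)-3-(3-methylbut-2-enyl)phenyl]propanoyl}oxazolidin-2-one | COCOc1ccc(C[C@H](c2ccc(O[Si](C(C)C)(C(C)C)C(C)C)c3c2OC(C)(C)C=C3)C(=O)N2[C@H](Cc3ccccc3)COC2=O)c(OC)c1CC=C(C)C | intermediate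
22 | (2R)-2-[2,2-dimethyl-5-(triisopropylsilyloxy)-2H-chromen-8-yl]-3-[2-methoxy-4-(methoxymethoxy)-3-(3-methylbut-2-enyl)phenyl]propan-1-ol | COCOc1ccc(C[C@H](c2ccc(O[Si](C(C)C)(C(C)C)C(C)C)c3c2OC(C)(C)C=C3)CO)c(OC)c1CC=C(C)C | intermediate
23 | (2R)-2-[2,2-dimethyl-5-(triisopropylsilyloxy)-2H-chromen-8-yl]-3-[2-methoxy-4-(methoxymethoxy)-3-(3-methylbut-2-enyl)phenyl]propyl acetate | COCOc1ccc(C[C@H](c2ccc(O[Si](C(C)C)(C(C)C)C(C)C)c3c2OC(C)(C)C=C3)COC(C)=O)c(OC)c1CC=C(C)C | intermediate
24 | trimethylsilyl ether of 25 at the 7-oxygen | COc1c(CC=C(C)C)c(O[Si](C)(C)C)ccc1C[C@H](c1ccc(O[Si](C(C)C)(C(C)C)C(C)C)c2c1OC(C)(C)C=C2)COC(C)=O | intermediate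
25 | (2R)-2-[2,2-dimethyl-5-(triisopropylsilyloxy)-2H-chromen-8-yl]-3-[4-hydroxy-2-methoxy-3-(3-methylbut-2-enyl)phenyl]propyl acetate | COc1c(CC=C(C)C)c(O)ccc1C[C@H](c1ccc(O[Si](C(C)C)(C(C)C)C(C)C)c2c1OC(C)(C)C=C2)COC(C)=O | intermediate
26 | (2R)-3-[1,2-dimethoxy-3-(3-methylbut-2-enyl)-4-oxocyclohexa-2,5-dien-1-yl]-2-[2,2-dimethyl-5-(triisopropylsilyloxy)-2H-chromen-8-yl]propyl acetate, both epimers at the quaternary ring carbon (C4a) | COC1=C(CC=C(C)C)C(=O)C=CC1(OC)C[C@H](c1ccc(O[Si](C(C)C)(C(C)C)C(C)C)c2c1OC(C)(C)C=C2)COC(C)=O | intermediate
27 | 4-[(2R)-2-[2,2-dimethyl-5-(triisopropylsilyloxy)-2H-chromen-8-yl]-3-hydroxypropyl]-3,4-dimethoxy-2-(3-methylbut-2-enyl)cyclohexa-2,5-dien-1-one, both epimers at C4a | COC1=C(CC=C(C)C)C(=O)C=CC1(OC)C[C@H](c1ccc(O[Si](C(C)C)(C(C)C)C(C)C)c2c1OC(C)(C)C=C2)CO | intermediate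
28 | (3R)-3-[2,2-dimethyl-5-(triisopropylsilyloxy)-2H-chromen-8-yl]-4a,5-dimethoxy-6-(3-methylbut-2-enyl)-2,3,4,4a,8,8a-hexahydrochromen-7-one, mixture at C4a and C8a | COC1=C(CC=C(C)C)C(=O)CC2OC[C@@H](c3ccc(O[Si](C(C)C)(C(C)C)C(C)C)c4c3OC(C)(C)C=C4)CC12OC | intermediate
29 | (3R)-3-[2,2-dimethyl-5-(triisopropylsilyloxy)-2H-chromen-8-yl]-5-methoxy-6-(3-methylbut-2-enyl)chroman-7-ol | COc1c(CC=C(C)C)c(O)cc2c1C[C@H](c1ccc(O[Si](C(C)C)(C(C)C)C(C)C)c3c1OC(C)(C)C=C3)CO2 | intermediate
30 | (3R)-3-(5-hydroxy-2,2-dimethyl-2H-chromen-8-yl)-5-methoxy-6-(3-methylbut-2-enyl)chroman-7-ol | COc1c(CC=C(C)C)c(O)cc2c1C[C@H](c1ccc(O)c3c1OC(C)(C)C=C3)CO2 | target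

## Step count and least certain steps

Total step count: 18. Longest linear sequence: 14 steps (8 to 30 through steps 5 to 18). The ring-A branch (1 to 7, steps 1 to 4) runs in parallel.

**Step 17 (key step, the one step that carries the label "Proposed new method:").** The most likely failure is slow ionization at C4a, because the cation gains no resonance help from the oxygens on C5 and C7. The oxa-Michael addition could then revert under acid, and the regenerated dienone could undergo a dienone–phenol shift of the side chain. Exchange of the C5 methoxy group by the alkoxide is a second, reversible diversion. Partial loss of the aryl silyl group to methoxide would not divert material, since step 18 removes that group in any case.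
Fallback, known chemistry, from 26 back to 29: the sequence is stopped after the K2CO3 treatment and the bicyclic adduct 28 is isolated. Its enolate, which can form only towards C8, is trapped with LiN(SiMe3)2 and Me3SiCl in THF at −78 °C as the trimethylsilyl dienol ether F1. Saegusa–Ito oxidation with Pd(OAc)2 in MeCN gives the 4a-methoxy dienone F2 with the C8–C8a double bond. Zn in AcOH then expels the C4a methoxy group reductively and gives 29, where the route is rejoined. Aromatization is thus reached by oxidation and reduction instead of by ionization.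

**Step 16.** The most likely failures are attack of the solvent at the free ortho carbon C8 instead of C4a, and oxidative loss of a benzylic hydrogen of the ortho-prenyl group to a quinone methide. Both follow from the high electron density of the ring.
Fallback, from 25 back to 29: the phenolate of 25 is oxygenated at C4a with singlet oxygen generated from KHSO5 (as 2KHSO5·KHSO4·K2SO4) and NaHCO3 in aqueous MeCN, giving the hydroperoxy dienone F3. Me2S reduces it to the para-quinol F4. The para-quinol F4 is then taken through the conditions of step 17: K2CO3 in MeOH gives the deacetylated quinol F5 and its bicyclic adduct F6, and the acid removes water in place of methanol to give 29. The ene reaction of the prenyl group with singlet oxygen is the limitation of this path.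

**Step 3.** The most likely failures are metalation at a carbon other than the one between the two oxygens, because the dianion aggregates or dissolves poorly, and proton transfer from the new benzylic and allylic methylene of the product to unreacted aryl metal, which would lead to double alkylation.
Fallback, from 8 and 10 back to 6, with regiocontrol by a hydrogen bond instead of by metalation: 8 is alkylated at its free 4-hydroxyl with 10 (K2CO3, KI, acetone) to the propargyl ether F7. Semihydrogenation over Pd on CaCO3 poisoned with Pb(OAc)2 and quinoline gives the 1,1-dimethylallyl ether F8. Heating brings about the aromatic Claisen rearrangement to the carbon between the oxygens and gives the 3-prenyl dihydroxybenzaldehyde F9. MeOCH2Cl with K2CO3 then protects the non-chelated 4-hydroxyl and gives the mono-acetal F10. MeI with K2CO3 in DMF methylates the chelated 2-hydroxyl and gives the fully substituted aldehyde F11. NaBH4 reduces the aldehyde F11 to 6, where the route is rejoined.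

**Step 15.** The most likely failure is incomplete cleavage of the acetal or partial loss of the acetate when the silyl triflate is not fully buffered.
Fallback, from 22 back to 25: the acetal is removed before acetylation with dilute HCl in MeOH, giving the phenol alcohol F12. Both hydroxyls are acetylated with Ac2O and pyridine to the diacetate F13. The aryl acetate alone is then cleaved with NH4OAc in aqueous MeOH, which gives 25.

**Step 6.** The most likely failure is slow etherification of the hydrogen-bonded hydroxyl, so that loss of the silyl group to the amidine base competes.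
Fallback, from 9 back to 13: the hydrogen bond is removed by reducing 9 with NaBH4 to the hydroxymethyl phenol F14. Its phenol is etherified with 10 (DBU, CuCl2 cat.) to the propargyl aryl ether F15. Heating in xylenes gives, through the allenyl phenol F16, the chromenyl methanol F17. MnO2 in CH2Cl2 then returns the aldehyde 13.

## Further compounds

F1 | step 17 | (3R)-3-[2,2-dimethyl-5-(triisopropylsilyloxy)-2H-chromen-8-yl]-4a,5-dimethoxy-6-(3-methylbut-2-enyl)-7-(trimethylsilyloxy)-3,4,4a,8a-tetrahydro-2H-chromene | COC1=C(CC=C(C)C)C(O[Si](C)(C)C)=CC2OC[C@@H](c3ccc(O[Si](C(C)C)(C(C)C)C(C)C)c4c3OC(C)(C)C=C4)CC12OC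
F2 | step 17 | (3R)-3-[2,2-dimethyl-5-(triisopropylsilyloxy)-2H-chromen-8-yl]-4a,5-dimethoxy-6-(3-methylbut-2-enyl)-2,3,4,4a-tetrahydrochromen-7-one | COC1=C(CC=C(C)C)C(=O)C=C2OC[C@@H](c3ccc(O[Si](C(C)C)(C(C)C)C(C)C)c4c3OC(C)(C)C=C4)CC12OC
F3 | step 16 | (2R)-2-[2,2-dimethyl-5-(triisopropylsilyloxy)-2H-chromen-8-yl]-3-[1-hydroperoxy-2-methoxy-3-(3-methylbut-2-enyl)-4-oxocyclohexa-2,5-dien-1-yl]propyl acetate | COC1=C(CC=C(C)C)C(=O)C=CC1(OO)C[C@H](c1ccc(O[Si](C(C)C)(C(C)C)C(C)C)c2c1OC(C)(C)C=C2)COC(C)=O
F4 | step 16 | (2R)-2-[2,2-dimethyl-5-(triisopropylsilyloxy)-2H-chromen-8-yl]-3-[1-hydroxy-2-methoxy-3-(3-methylbut-2-enyl)-4-oxocyclohexa-2,5-dien-1-yl]propyl acetate | COC1=C(CC=C(C)C)C(=O)C=CC1(O)C[C@H](c1ccc(O[Si](C(C)C)(C(C)C)C(C)C)c2c1OC(C)(C)C=C2)COC(C)=O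
F5 | step 16 | 4-[(2R)-2-[2,2-dimethyl-5-(triisopropylsilyloxy)-2H-chromen-8-yl]-3-hydroxypropyl]-4-hydroxy-3-methoxy-2-(3-methylbut-2-enyl)cyclohexa-2,5-dien-1-one | COC1=C(CC=C(C)C)C(=O)C=CC1(O)C[C@H](c1ccc(O[Si](C(C)C)(C(C)C)C(C)C)c2c1OC(C)(C)C=C2)CO
F6 | step 16 | (3R)-3-[2,2-dimethyl-5-(triisopropylsilyloxy)-2H-chromen-8-yl]-4a-hydroxy-5-methoxy-6-(3-methylbut-2-enyl)-2,3,4,4a,8,8a-hexahydrochromen-7-one | COC1=C(CC=C(C)C)C(=O)CC2OC[C@@H](c3ccc(O[Si](C(C)C)(C(C)C)C(C)C)c4c3OC(C)(C)C=C4)CC12O
F7 | step 3 | 2-hydroxy-4-(2-methylbut-3-yn-2-yloxy)benzaldehyde | O=Cc1ccc(OC(C)(C)C#C)cc1O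
F8 | step 3 | 2-hydroxy-4-(2-methylbut-3-en-2-yloxy)benzaldehyde | O=Cc1ccc(OC(C)(C)C=C)cc1O
F9 | step 3 | 2,4-dihydroxy-3-(3-methylbut-2-enyl)benzaldehyde | O=Cc1ccc(O)c(CC=C(C)C)c1O
F10 | step 3 | 2-hydroxy-4-(methoxymethoxy)-3-(3-methylbut-2-enyl)benzaldehyde | O=Cc1ccc(OCOC)c(CC=C(C)C)c1O
F11 | step 3 | 2-methoxy-4-(methoxymethoxy)-3-(3-methylbut-2-enyl)benzaldehyde | COCOc1ccc(C=O)c(OC)c1CC=C(C)C
F12 | step 15 | 4-[(2R)-2-[2,2-dimethyl-5-(triisopropylsilyloxy)-2H-chromen-8-yl]-3-hydroxypropyl]-3-methoxy-2-(3-methylbut-2-enyl)phenol | COc1c(CC=C(C)C)c(O)ccc1C[C@H](c1ccc(O[Si](C(C)C)(C(C)C)C(C)C)c2c1OC(C)(C)C=C2)CO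
F13 | step 15 | (2R)-3-[4-acetoxy-2-methoxy-3-(3-methylbut-2-enyl)phenyl]-2-[2,2-dimethyl-5-(triisopropylsilyloxy)-2H-chromen-8-yl]propyl acetate | COc1c(CC=C(C)C)c(OC(C)=O)ccc1C[C@H](c1ccc(O[Si](C(C)C)(C(C)C)C(C)C)c2c1OC(C)(C)C=C2)COC(C)=O
F14 | step 6 | 2-(hydroxymethyl)-5-(triisopropylsilyloxy)phenol | OCc1ccc(O[Si](C(C)C)(C(C)C)C(C)C)cc1O
F15 | step 6 | [2-(2-methylbut-3-yn-2-yloxy)-4-(triisopropylsilyloxy)phenyl]methanol | OCc1ccc(O[Si](C(C)C)(C(C)C)C(C)C)cc1OC(C)(C)C#C
F16 | step 6 | 2-(hydroxymethyl)-6-(3-methylbuta-1,2-dienyl)-5-(triisopropylsilyloxy)phenol | OCc1ccc(O[Si](C(C)C)(C(C)C)C(C)C)c(C=C=C(C)C)c1O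
F17 | step 6 | [2,2-dimethyl-5-(triisopropylsilyloxy)-2H-chromen-8-yl]methanol | OCc1ccc(O[Si](C(C)C)(C(C)C)C(C)C)c2c1OC(C)(C)C=C2
A1 | alternative 1 | 3-methoxy-5-(methoxymethoxy)-4-(3-methylbut-2-enyl)-2-[(4-methylphenyl)sulfonylmethyl]phenol | COc1c(CC=C(C)C)c(OCOC)cc(O)c1CS(=O)(=O)c1ccc(C)cc1
A2 | alternative 1 | 2-[2,2-dimethyl-5-(methoxymethoxy)-2H-chromen-8-yl]acetic acid | OC(=O)Cc1ccc(OCOC)c2c1OC(C)(C)C=C2
A3 | alternative 1 | (3R)-3-[2,2-dimethyl-5-(methoxymethoxy)-2H-chromen-8-yl]-5-methoxy-7-(methoxymethoxy)-6-(3-methylbut-2-enyl)chroman-2-one | COc1c(CC=C(C)C)c(OCOC)cc2c1C[C@H](c1ccc(OCOC)c3c1OC(C)(C)C=C3)C(=O)O2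
A4 | alternative 2 | 2-(3-methylbut-2-enyl)-3-(triisopropylsilyloxy)cyclobut-2-en-1-one | CC(C)=CCC1=C(O[Si](C(C)C)(C(C)C)C(C)C)CC1=O
A5 | alternative 2 | tert-butyl{[(2R)-2-[2,2-dimethyl-5-(triisopropylsilyloxy)-2H-chromen-8-yl]-5-methoxypent-4-ynyl]oxy}dimethylsilane | COC#CC[C@H](c1ccc(O[Si](C(C)C)(C(C)C)C(C)C)c2c1OC(C)(C)C=C2)CO[Si](C)(C)C(C)(C)C
A6 | alternative 2 | 2-[(2R)-3-(tert-butyldimethylsilyloxy)-2-[2,2-dimethyl-5-(triisopropylsilyloxy)-2H-chromen-8-yl]propyl]-3-methoxy-4-(3-methylbut-2-enyl)-5-(triisopropylsilyloxy)phenol | COc1c(CC=C(C)C)c(O[Si](C(C)C)(C(C)C)C(C)C)cc(O)c1C[C@H](c1ccc(O[Si](C(C)C)(C(C)C)C(C)C)c2c1OC(C)(C)C=C2)CO[Si](C)(C)C(C)(C)C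
A7 | alternative 3 | 1-[(3R)-5-methoxy-7-(methoxymethoxy)-6-(3-methylbut-2-enyl)chroman-3-yl]propan-2-one | COc1c(CC=C(C)C)c(OCOC)cc2c1C[C@H](CC(C)=O)CO2
A8 | alternative 3 | methyl acrylate | C=CC(=O)OC
A9 | alternative 3 | 4-[(3R)-5-methoxy-7-(methoxymethoxy)-6-(3-methylbut-2-enyl)chroman-3-yl]cyclohexane-1,3-dione, mixture of epimers at the ring-B carbon | COc1c(CC=C(C)C)c(OCOC)cc2c1C[C@H](C1CCC(=O)CC1=O)CO2
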